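**Remark.** Atoms carry daucane numbers: five-membered ring C1(Me)–C2–C3–C4(OH)(iPr)–C5(H), seven-membered ring C5–C6(O-acyl)–C7–C8(Me)–C9–C10(OH)–C1. α is the face of H5, β the face of the C1 methyl, and descriptors in "dauc-" names refer to this numbering.

## Structural features

The target is a daucane (bicyclo[5.3.0]decane): a cyclopentane (C1–C5) trans-fused through C1–C5 to a cycloheptane (C5–C10, C1). C1 is an all-carbon quaternary centre carrying the angular methyl, and C5 is a methine. Seven stereocentres are present, and they form one unbroken chain C4–C5–C6 and C8–C9–C10–C1 around the ring fusion. C4 is a tertiary carbinol with its hydroxyl on the β face and its isopropyl on the α face. The three oxygens of the seven-membered ring (C6 ester, C8–C9 oxirane, C10 hydroxyl) all lie on the α face, syn to H5 and anti to the C1 methyl. The fragile groups are the angelate (Z to E isomerisation to the tiglate under base, nucleophilic catalysis or heat) and the trisubstituted epoxide next to a free secondary alcohol (acid opening, Payne-type migration). The real difficulty is the trans-fused, densely oxygenated seven-membered ring: closing it next to a quaternary carbon, placing the C8 methyl and the C8–C9 oxidation correctly, and acylating only one of two secondary hydroxyls. Without the epoxide oxygen, C8=C9 is an alkene that is allylic to C10–OH and homoallylic to the C6 carbinol. The key step uses this: C6–C7 is the bond an allylsilane (C7=C8, silicon on C9) makes with a C6 aldehyde, so the ring, the C6 stereocentre and the alkene position arise together.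

## Logic of the disconnections

**26 to 25.** The two C–O bonds of the oxirane are cut. The epoxide is the most sensitive group and is cis to the allylic C10 hydroxyl, which is the retron of a hydroxyl-directed epoxidation. 25 has one ring and two stereocentres fewer. The forward step must deliver oxygen only to the α face of C8=C9 and leave the electron-poor angelate alkene alone.

**25 to 24 to 21 + 22.** The O–Si bonds at C10 and C4 and then the C6–O acyl bond are cut. The ester has to be introduced while the other secondary oxygen (C10) is blocked, and 22 is commercial. 21 carries only robust groups. The forward steps must acylate a hindered alcohol without Z/E isomerisation and remove silicon without acyl migration.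

**21 to 20.** The C6–C7 bond is cut (key step). A homoallylic alcohol with the alkene at C8=C9 is the retron of an allylsilane adding to an aldehyde with silicon leaving from C9. The seven-membered ring and the C6 stereocentre disappear, and 20 is a trans-1,2-disubstituted cyclopentane with an open arm. The forward step needs a seven-membered closure, facial control at C6 and a C10 oxygen that cannot eliminate. Both oxygens are therefore triethylsilyl ethers: a trimethylsilyl ether on the tertiary C4 oxygen would be too labile towards BF3 and chromatography, and a tert-butyldimethylsilyl ether on the neopentyl C10 oxygen would be too hard to remove beside an angelate.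

**20 to 17.** The aldehyde is returned to its dimethyl acetal and the two O–Si bonds are cut. The C6 aldehyde cannot coexist with the Grignard and allylboration steps. Protection and unmasking are merged into one operation. The forward step must free the aldehyde without protic acid, because a β-hydroxysilane and an allylsilane are present.

**17 to 11 + 12.** The C9–C10 bond is cut. The anti O/Si pair at C10/C9 is the retron of an (E)-γ-silylallylboration, which sets both centres from the reagent. The whole C7–C9 arm comes from commercial 12, leaving a one-carbon aldehyde on C1. The forward step needs boron at the terminus remote from silicon, E geometry and Re-face attack.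

**11 to 10 to 9.** The C10 oxidation level is adjusted and C10–O is traced back to C10–Si. A silylmethyl group is a hydroxymethyl equivalent that survives organometallic steps. The forward steps must oxidise C–Si and the primary alcohol without touching the acetal or the tertiary alcohol.

**9 to 7 + 8.** The C4–isopropyl bond is cut. A tertiary carbinol comes from a ketone, and the adjacent C5 substituent should direct the addition. 8 is commercial. The forward step must add rather than enolise or reduce, and must attack anti to the C5 substituent.

**7 to 5 + 6.** The C5–C6 bond is cut. The enol silane from the conjugate addition is regiodefined at C4–C5 (deprotonation would go to C3), and 6 delivers C6 at the aldehyde oxidation level. The forward step must alkylate the hindered C5 trans to the silylmethyl group without eliminating methanol.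

**5 to 1 + 2.** The C1–C10 bond is cut. The quaternary stereocentre is made by catalytic asymmetric conjugate addition to a commercial enone, with the enolate trapped. The forward step needs enantiofacial control on a β-substituted cyclopentenone and transfer of a silylmethyl group from copper.

## Other disconnections considered

**Alternative 1:** Dearomative Buchner ring expansion.
- **Cut:** both bonds from C5 into the rings (C1–C5 and C5–C6), leading back to the arene-tethered diazoketone A1.
- **Forward key step:** Rh2(S-PTTL)4 would generate the carbene, which adds across the arene C1–C6 bond; the norcaradiene opens to the cycloheptatriene-fused cyclopentanone A2. A2 is correctly named 4-methoxy-6-methyl-3,8a-dihydroazulen-1(2H)-one: the enol ether carbon is azulene C4 (target C10), whereas a locant of 8 would place it next to the sp3 fusion carbon.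
- **In favour:** both rings, the C8 methyl and oxygen at C4 and C10 come from a flat aromatic in one catalytic asymmetric step. A1 is a few routine steps from a commercial arylpropanoic acid. On speed to the bicyclic skeleton this is better than the chosen plan.
- **Against here:**
  - The only stereocentre of A2 (C5) is α to a ketone and allylic to a triene, so it should epimerise or drift into conjugation easily.
  - The ortho methoxy group can intercept the carbenoid (ylide formation, addition across the other ortho bond, aromatic substitution).
  - C1 (quaternary methyl), C4, C6, C8/C9 and C10 would all have to be set afterwards on a polyene with three similar C=C bonds.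
- **Comparison:** the key step forms two bonds and two rings, against one bond and one ring in the chosen plan, and is catalytic in the chiral element. The chosen plan reaches its cyclisation with five stereocentres and every substituent already in place and needs three steps afterwards. A2 would need a long, poorly controlled endgame, so the overall step count favours the chosen plan.

**Alternative 2:** Carbene-catalysed desymmetrising benzoin.
- **Cut:** the C4–C5 bond, leading back to the aldehyde-tethered symmetric cycloheptane-1,3-dione A3.
- **Forward key step:** a chiral triazolylidene carbene would turn the aldehyde into its acyl-anion equivalent, which adds to one enantiotopic ketone to give the cis-fused ketol A4.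
- **In favour:** A3 is one Michael step from a commercial dione. The benzoin is organocatalytic and sets the quaternary C1 by desymmetrisation. On that point it is better than the chosen plan, whose conjugate addition (step 1) is its least secure step.
- **Against here:**
  - The oxygen pattern does not fit. A4 has a tertiary hydroxyl at C5, where the target has hydrogen trans to the methyl, and the benzoin gives the cis relationship.
  - C5 would have to be deoxygenated with control of the ring fusion after isopropyl addition to C4, and retro-benzoin is a risk under base.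
  - C6 to C9 are bare methylenes. The C6 oxygen, the C8 methyl and the C8=C9 alkene would all have to be introduced from the single C10 ketone.
- **Comparison:** equal or better in ring construction and catalysis. It is clearly worse in functional-group match and in step count after the key step, whereas the chosen cyclisation product already carries C6–OH, C8-Me, C8=C9 and C10–O.

**Alternative 3:** Wieland–Miescher decalin reshaped by semipinacol shift.
- **Cut:** the C1–C5 bond, made by a 1,2-shift that converts a decalin into the hydroazulene.
- **Forward key step:** starting from the (S)-Wieland–Miescher ketone A5, the cis-decalin hydroxy mesylate A6 would be treated with Et2AlCl. C1 migrates from C6 to C5 anti to the leaving group, giving the trans-fused hydroxy ketone A7.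
- **In favour:** A5 is available in high enantiomeric purity, a more reliable source of C1 than step 1 of the chosen plan. The shift is stereospecific (inversion at C5 gives the trans fusion), which is better than a selectivity that depends on a transition-state preference. A7 has C1, C4 and C5 as in the target, with differentiated carbonyls at C6 and C10. Its free C4 hydroxyl could direct an anti-selective reduction of the C6 ketone.
- **Against here:**
  - The mesylate carbon of A6 lies between two tertiary carbinols (C4 and C6), each with a ring bond anti to an equatorial leaving group, so contraction towards C4 (acylcyclopentane) competes unless the C4 hydroxyl is differentiated.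
  - The C5/C6 diol of A6 must sit on the methyl-bearing face, which needs a hydroxyl-directed dihydroxylation against the normal steric preference.
  - A7 is a β-hydroxy ketone with an epimerisable C5 (retro-aldol, trans to cis drift under the Lewis acid).
  - The C8 methyl and the C8=C9 alkene are missing and would have to be built from the C10 ketone by several steps.
- **Comparison:** equal on the cyclopentane stereocentres and better on absolute-configuration security. It is weaker on the seven-membered ring substituents and longer overall: about six to seven steps to A7 plus at least as many afterwards, against eleven in total.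

Key step: step 8

## Route

**Step 1**
Reactants: 1 3-methylcyclopent-2-en-1-one; 2 (chloromethyl)dimethyl(propan-2-yloxy)silane
Product: 5 (S)-3-methyl-3-{[dimethyl(propan-2-yloxy)silyl]methyl}-1-(trimethylsilyloxy)cyclopent-1-ene, via Grignard reagent 3 (not isolated), via magnesium enolate 4 (not isolated)
Conditions: 2, Mg, Et2O, rt; Cu(OTf)2 (3 mol %), chiral hydroxyalkyl-imidazolinium salt (NHC precursor, 4 mol %), Et2O, 0 °C, then 1; TMSCl, Et3N, DMPU, 0 °C to rt
Reagents that add atoms: (chloromethyl)dimethyl(propan-2-yloxy)silane 2, CC(C)O[Si](C)(C)CCl; chlorotrimethylsilane, C[Si](C)(C)Cl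
Why: Copper–NHC-catalysed asymmetric conjugate addition of a primary Grignard reagent to a β-substituted cyclic enone; the ligand antipode is chosen so that the silylmethyl group adds to the enone face that gives the (S)-quaternary C1. Silylation of the magnesium enolate fixes the C4–C5 enolate, which deprotonation of the ketone (towards C3) could not provide.

**Step 2**
Reactants: 5 (S)-3-methyl-3-{[dimethyl(propan-2-yloxy)silyl]methyl}-1-(trimethylsilyloxy)cyclopent-1-ene; 6 trimethyl orthoformate
Product: 7 (2S,3S)-2-(dimethoxymethyl)-3-methyl-3-{[dimethyl(propan-2-yloxy)silyl]methyl}cyclopentan-1-one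
Conditions: 6, TMSOTf (0.1 equiv), CH2Cl2, −78 °C; Et3N quench
Reagents that add atoms: trimethyl orthoformate 6, COC(OC)OC
Why: Mukaiyama-type alkylation of the enol silane by the dimethoxycarbenium ion; the electrophile should enter C5 anti to the bulkier silylmethyl group on C1, placing C6 trans to C10. C5 stays epimerisable, so a minor cis isomer can be equilibrated with DBU in a non-alcoholic solvent and recycled.

**Step 3**
Reactants: 7 (2S,3S)-2-(dimethoxymethyl)-3-methyl-3-{[dimethyl(propan-2-yloxy)silyl]methyl}cyclopentan-1-one; 8 isopropylmagnesium chloride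
Product: 9 (1R,2R,3S)-2-(dimethoxymethyl)-3-methyl-1-(propan-2-yl)-3-{[dimethyl(propan-2-yloxy)silyl]methyl}cyclopentan-1-ol
Conditions: 8 (2 M in THF), LaCl3·2LiCl (1 equiv), THF, 0 °C; aq NH4Cl
Reagents that add atoms: isopropylmagnesium chloride 8, CC(C)[Mg]Cl
Why: Lanthanum-promoted Grignard 1,2-addition suppresses the enolisation and β-hydride reduction typical of iPrMgCl with hindered cyclopentanones. The nucleophile should attack the carbonyl face anti to the adjacent C5 acetal substituent, giving the C4 hydroxyl cis to C6 (4R).

**Step 4**
Reactants: 9 (1R,2R,3S)-2-(dimethoxymethyl)-3-methyl-1-(propan-2-yl)-3-{[dimethyl(propan-2-yloxy)silyl]methyl}cyclopentan-1-ol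
Product: 10 (1R,2R,3S)-2-(dimethoxymethyl)-3-(hydroxymethyl)-3-methyl-1-(propan-2-yl)cyclopentan-1-ol
Conditions: 30% H2O2, KF, KHCO3, THF–MeOH (1:1), rt to 40 °C
Reagents that add atoms: hydrogen peroxide, OO
Why: Tamao–Fleming oxidation of the alkoxysilane to the primary alcohol; the basic peroxide medium leaves the dimethyl acetal and the tertiary alcohol untouched.

**Step 5**
Reactants: 10 (1R,2R,3S)-2-(dimethoxymethyl)-3-(hydroxymethyl)-3-methyl-1-(propan-2-yl)cyclopentan-1-ol
Product: 11 (1S,2R,3R)-2-(dimethoxymethyl)-3-hydroxy-1-methyl-3-(propan-2-yl)cyclopentane-1-carbaldehyde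
Conditions: Dess–Martin periodinane, NaHCO3, CH2Cl2, 0 °C to rt
Reagents that add atoms: none
Why: Dess–Martin oxidation of the neopentyl primary alcohol; the tertiary hydroxyl cannot be oxidised, the buffer protects the acetal, and the aldehyde has no α-hydrogen. The C4 hydroxyl is trans to the formyl group on the ring, so no lactol should form.

**Step 6**
Reactants: 11 (1S,2R,3R)-2-(dimethoxymethyl)-3-hydroxy-1-methyl-3-(propan-2-yl)cyclopentane-1-carbaldehyde; 12 trimethyl(2-methylallyl)silane
Product: 17 (1R,2R,3S)-2-(dimethoxymethyl)-3-[(1S,2R)-1-hydroxy-3-methyl-2-(trimethylsilyl)but-3-en-1-yl]-3-methyl-1-(propan-2-yl)cyclopentan-1-ol, via allyllithium 13 (not isolated), via borate complex 14 (not isolated), via allylborane 15 (not isolated), via borinate 16 (not isolated)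
Conditions: 12 (2.5 equiv), s-BuLi, TMEDA, THF, −78 to −30 °C; (+)-Ipc2BOMe, −78 °C; BF3·OEt2; 11, −78 to −20 °C; aq NaHCO3, 30% H2O2, 0 °C to rt
Reagents that add atoms: trimethyl(2-methylallyl)silane 12, CC(=C)C[Si](C)(C)C
Why: Reagent-controlled γ-silylallylboration with a diisopinocampheylborane: the (E)-γ-silylallylborane reacts through a closed chair transition state, so O and Si come out anti. The isopinocampheyl groups derived from (−)-α-pinene are expected, by the usual facial preference of these reagents, to direct attack to the Re face of the aldehyde, setting 10S and 9R. Buffered oxidative work-up avoids Peterson elimination of the β-hydroxysilane.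

**Step 7**
Reactants: 17 (1R,2R,3S)-2-(dimethoxymethyl)-3-[(1S,2R)-1-hydroxy-3-methyl-2-(trimethylsilyl)but-3-en-1-yl]-3-methyl-1-(propan-2-yl)cyclopentan-1-ol
Product: 20 (1R,2R,5S)-5-methyl-5-[(1S,2R)-3-methyl-1-(triethylsilyloxy)-2-(trimethylsilyl)but-3-en-1-yl]-2-(propan-2-yl)-2-(triethylsilyloxy)cyclopentane-1-carbaldehyde, via bis-silyl acetal 18 (not isolated), via collidinium salt 19 (not isolated)
Conditions: TESOTf (5 equiv), 2,4,6-collidine (8 equiv), CH2Cl2, −78 to 0 °C; then H2O, 0 °C to rt
Reagents that add atoms: triethylsilyl trifluoromethanesulfonate, CC[Si](CC)(CC)OS(=O)(=O)C(F)(F)F; water, O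
Why: The silyl triflate silylates both hydroxyls and, with collidine, converts the dimethyl acetal into a weakly electrophilic collidinium N,O-acetal salt that water hydrolyses to the aldehyde (silyl triflate–pyridine acetal cleavage). No protic acid reaches the β-silyloxy allylsilane, and no stereocentre is touched.

**Step 8**
Reactants: 20 (1R,2R,5S)-5-methyl-5-[(1S,2R)-3-methyl-1-(triethylsilyloxy)-2-(trimethylsilyl)but-3-en-1-yl]-2-(propan-2-yl)-2-(triethylsilyloxy)cyclopentane-1-carbaldehyde
Product: 21 (1S,4R,5S,6S,10R)-4,10-bis(triethylsilyloxy)dauc-8-en-6-ol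
Conditions: BF3·OEt2 (1.5 equiv), 2,6-di-tert-butyl-4-methylpyridine (0.5 equiv), CH2Cl2 (0.005 M), −78 °C; aq NaHCO3
Reagents that add atoms: none
Why: BF3 binds the C6 aldehyde; the terminal carbon C7 of the 2-methylallylsilane adds to C6, the developing tertiary cation at C8 is stabilised by the C9–Si bond, and loss of silicon from C9 leaves the C8=C9 alkene (anti SE2′). The closest known reaction type is the intramolecular Hosomi–Sakurai cyclisation of allylsilanes onto aldehydes, used for cycloheptenols and hydroazulenes. The seven-membered ring closes in the 7-exo-trig mode at the carbonyl carbon with the allylsilane reacting endo, so the new alkene is endocyclic and necessarily Z. The one new stereocentre, C6, is set by a chair-like transition state imposed by the trans-disubstituted cyclopentane: C2 and C4 must be pseudo-equatorial on the forming ring, so the BF3-bound oxygen points outward (anti to C1) and the aldehyde hydrogen takes the crowded pocket between the C1 methyl and the C4 silyloxy group, giving 6S (6α-OH). The anti relationship of C10–O and C9–Si puts silicon on the face of the allyl unit opposite to the incoming C6 in this chair, as anti SE2′ requires. The step needs C6 facial selectivity, a fixed alkene position and no Peterson elimination: the first comes from the chair and the bulky non-chelating C4 silyl ether, the second from silicon on C9, and the third from the silylated C10 oxygen lying syn-clinal, not antiperiplanar, to the C–Si bond. High dilution and the hindered pyridine suppress intermolecular allylation and protodesilylation.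

**Step 9**
Reactants: 21 (1S,4R,5S,6S,10R)-4,10-bis(triethylsilyloxy)dauc-8-en-6-ol; 22 angelic acid, (Z)-2-methylbut-2-enoic acid
Product: 24 (1S,4R,5S,6S,10R)-4,10-bis(triethylsilyloxy)dauc-8-en-6-yl (Z)-2-methylbut-2-enoate, via mixed anhydride 23 (not isolated)
Conditions: 22, 2,4,6-Cl3C6H2COCl, Et3N, PhMe, rt; then 21, PhMe, 80 °C
Reagents that add atoms: angelic acid 22, C/C=C(/C)C(=O)O
Why: Yamaguchi esterification: the hindered aroyl carbonyl of the mixed anhydride steers the alcohol to the angeloyl carbonyl, and omitting DMAP and strong base keeps the Z-alkene from isomerising to the tiglate. Only C6–OH is free, so the two secondary oxygens are differentiated.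

**Step 10**
Reactants: 24 (1S,4R,5S,6S,10R)-4,10-bis(triethylsilyloxy)dauc-8-en-6-yl (Z)-2-methylbut-2-enoate
Product: 25 (1S,4R,5S,6S,10R)-4,10-dihydroxydauc-8-en-6-yl (Z)-2-methylbut-2-enoate
Conditions: HF·pyridine, pyridine, THF, 0 °C to rt
Reagents that add atoms: none
Why: Buffered HF·pyridine cleaves both triethylsilyl ethers under mildly acidic conditions, which should avoid the acyl migration and ester cleavage that basic fluoride could cause.

**Step 11**
Reactants: 25 (1S,4R,5S,6S,10R)-4,10-dihydroxydauc-8-en-6-yl (Z)-2-methylbut-2-enoate
Product: 26 (1S,4R,5S,6S,8R,9S,10S)-8,9-epoxy-4,10-dihydroxydaucan-6-yl (Z)-2-methylbut-2-enoate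
Conditions: VO(acac)2 (5 mol %), t-BuOOH (in decane, 1.5 equiv), CH2Cl2, 0 °C to rt
Reagents that add atoms: tert-butyl hydroperoxide, CC(C)(C)OO
Why: Vanadium-catalysed hydroxyl-directed epoxidation: the pseudo-axial allylic C10–OH binds the metal and delivers oxygen to the same (α) face of the electron-rich trisubstituted C8=C9 alkene, giving the cis-epoxy alcohol (8R,9S). The conjugated angelate alkene is not a substrate for this reagent.

## Compound list

1 | 3-methylcyclopent-2-en-1-one | CC1=CC(=O)CC1 | starting material
2 | (chloromethyl)dimethyl(propan-2-yloxy)silane | CC(C)O[Si](C)(C)CCl | starting material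
3 | {[dimethyl(propan-2-yloxy)silyl]methyl}magnesium chloride | CC(C)O[Si](C)(C)C[Mg]Cl | intermediate
4 | chloromagnesium C4–C5 enolate of (S)-3-methyl-3-{[dimethyl(propan-2-yloxy)silyl]methyl}cyclopentanone | Cl[Mg]OC1=C[C@@](C)(C[Si](C)(C)OC(C)C)CC1 | intermediate
5 | (S)-3-methyl-3-{[dimethyl(propan-2-yloxy)silyl]methyl}-1-(trimethylsilyloxy)cyclopent-1-ene | C[Si](C)(C)OC1=C[C@@](C)(C[Si](C)(C)OC(C)C)CC1 | intermediate
6 | trimethyl orthoformate | COC(OC)OC | starting material
7 | (2S,3S)-2-(dimethoxymethyl)-3-methyl-3-{[dimethyl(propan-2-yloxy)silyl]methyl}cyclopentan-1-one | COC(OC)[C@H]1C(=O)CC[C@]1(C)C[Si](C)(C)OC(C)C | intermediate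
8 | isopropylmagnesium chloride | CC(C)[Mg]Cl | starting material
9 | (1R,2R,3S)-2-(dimethoxymethyl)-3-methyl-1-(propan-2-yl)-3-{[dimethyl(propan-2-yloxy)silyl]methyl}cyclopentan-1-ol | COC(OC)[C@H]1[C@](O)(C(C)C)CC[C@]1(C)C[Si](C)(C)OC(C)C | intermediate
10 | (1R,2R,3S)-2-(dimethoxymethyl)-3-(hydroxymethyl)-3-methyl-1-(propan-2-yl)cyclopentan-1-ol | COC(OC)[C@H]1[C@](O)(C(C)C)CC[C@]1(C)CO | intermediate
11 | (1S,2R,3R)-2-(dimethoxymethyl)-3-hydroxy-1-methyl-3-(propan-2-yl)cyclopentane-1-carbaldehyde | COC(OC)[C@H]1[C@](O)(C(C)C)CC[C@]1(C)C=O | intermediate
12 | trimethyl(2-methylallyl)silane | CC(=C)C[Si](C)(C)C | starting material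
13 | [2-methyl-1-(trimethylsilyl)allyl]lithium | [Li]C([Si](C)(C)C)C(C)=C | intermediate
14 | lithium methoxybis(isopinocampheyl)[(E)-2-methyl-3-(trimethylsilyl)allyl]borate | [Li+].CO[B-](C/C(C)=C/[Si](C)(C)C)([C@H]1C[C@H]2C[C@@H]([C@@H]1C)C2(C)C)[C@H]1C[C@H]2C[C@@H]([C@@H]1C)C2(C)C | intermediate
15 | (E)-[2-methyl-3-(trimethylsilyl)allyl]bis(isopinocampheyl)borane, isopinocampheyl groups from (−)-α-pinene | C[Si](C)(C)/C=C(\C)CB([C@H]1C[C@H]2C[C@@H]([C@@H]1C)C2(C)C)[C@H]1C[C@H]2C[C@@H]([C@@H]1C)C2(C)C | intermediate
16 | diisopinocampheylborinate ester of 17 at the C10 oxygen | COC(OC)[C@H]1[C@](O)(C(C)C)CC[C@]1(C)[C@H](OB([C@H]2C[C@H]3C[C@@H]([C@@H]2C)C3(C)C)[C@H]2C[C@H]3C[C@@H]([C@@H]2C)C3(C)C)[C@H]([Si](C)(C)C)C(C)=C | intermediate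
17 | (1R,2R,3S)-2-(dimethoxymethyl)-3-[(1S,2R)-1-hydroxy-3-methyl-2-(trimethylsilyl)but-3-en-1-yl]-3-methyl-1-(propan-2-yl)cyclopentan-1-ol | COC(OC)[C@H]1[C@](O)(C(C)C)CC[C@]1(C)[C@H](O)[C@H]([Si](C)(C)C)C(C)=C | intermediate
18 | bis(triethylsilyl) ether of 17 (both hydroxyls silylated, dimethyl acetal intact) | COC(OC)[C@H]1[C@](O[Si](CC)(CC)CC)(C(C)C)CC[C@]1(C)[C@H](O[Si](CC)(CC)CC)[C@H]([Si](C)(C)C)C(C)=C | intermediate
19 | 1-[methoxy(cyclopentyl)methyl]-2,4,6-trimethylpyridinium triflate derived from 18 (N,O-acetal carbon as a mixture of epimers) | COC([n+]1c(C)cc(C)cc1C)[C@H]1[C@](O[Si](CC)(CC)CC)(C(C)C)CC[C@]1(C)[C@H](O[Si](CC)(CC)CC)[C@H]([Si](C)(C)C)C(C)=C.[O-]S(=O)(=O)C(F)(F)F | intermediate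
20 | (1R,2R,5S)-5-methyl-5-[(1S,2R)-3-methyl-1-(triethylsilyloxy)-2-(trimethylsilyl)but-3-en-1-yl]-2-(propan-2-yl)-2-(triethylsilyloxy)cyclopentane-1-carbaldehyde | O=C[C@H]1[C@](O[Si](CC)(CC)CC)(C(C)C)CC[C@]1(C)[C@H](O[Si](CC)(CC)CC)[C@H]([Si](C)(C)C)C(C)=C | intermediate
21 | (1S,4R,5S,6S,10R)-4,10-bis(triethylsilyloxy)dauc-8-en-6-ol | O[C@H]1CC(C)=C[C@@H](O[Si](CC)(CC)CC)[C@@]2(C)CC[C@@](O[Si](CC)(CC)CC)(C(C)C)[C@H]12 | intermediate
22 | angelic acid, (Z)-2-methylbut-2-enoic acid | C/C=C(/C)C(=O)O | starting material
23 | (Z)-2-methylbut-2-enoic 2,4,6-trichlorobenzoic anhydride | C/C=C(/C)C(=O)OC(=O)c1c(Cl)cc(Cl)cc1Cl | intermediate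
24 | (1S,4R,5S,6S,10R)-4,10-bis(triethylsilyloxy)dauc-8-en-6-yl (Z)-2-methylbut-2-enoate | C/C=C(/C)C(=O)O[C@H]1CC(C)=C[C@@H](O[Si](CC)(CC)CC)[C@@]2(C)CC[C@@](O[Si](CC)(CC)CC)(C(C)C)[C@H]12 | intermediate
25 | (1S,4R,5S,6S,10R)-4,10-dihydroxydauc-8-en-6-yl (Z)-2-methylbut-2-enoate | C/C=C(/C)C(=O)O[C@H]1CC(C)=C[C@@H](O)[C@@]2(C)CC[C@@](O)(C(C)C)[C@H]12 | intermediate
26 | (1S,4R,5S,6S,8R,9S,10S)-8,9-epoxy-4,10-dihydroxydaucan-6-yl (Z)-2-methylbut-2-enoate | C/C=C(/C)C(=O)O[C@H]1C[C@@]2(C)O[C@H]2[C@@H](O)[C@@]2(C)CC[C@@](O)(C(C)C)[C@H]12 | target

## Step count and least certain steps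

Total: 11 steps. Longest linear sequence: 11 steps (1 to 26).

**Step 8 (key step).** The most likely failure is erosion of facial selectivity at C6, through a boat-like ring or a transition state with the BF3-bound oxygen turned into the β pocket. A second risk is that a slow medium-ring closure lets protodesilylation or ionisation at C10 (assisted by the β-silicon) compete. Fallback for the stereochemical failure: it sets out from 20, whose cyclisation would then deliver mainly the C6 epimer, (1S,4R,5S,6R,10R)-4,10-bis(triethylsilyloxy)dauc-8-en-6-ol F1. F1 is esterified with 22 under Mitsunobu conditions (PPh3, DIAD, PhMe, 0 °C to rt). SN2 displacement from the open α face inverts C6 and gives 24 directly, where the fallback rejoins the route with step 9 absorbed.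

**Step 1.** A silylmethyl group transfers reluctantly from copper to a β,β-disubstituted enone, and the flat five-membered enone gives the chiral ligand little to discriminate; 1,2-addition may also compete. Fallback: enantiocontrol is moved to the allylboration. It sets out from 1 and 2, using a ligand-free addition (CuBr·SMe2, TMSCl) that gives the racemic enolate, that is 4 together with its mirror-image enolate F2. This is silylated to the racemic enol silane, 5 with its mirror image F3. Steps 2 to 5 then give the racemates containing the mirror-image keto acetal F4, the mirror-image tertiary alcohol F5, the mirror-image diol F6 and the mirror-image aldehyde F7. In step 6 the enantiopure borane 15 attacks the Re face of both aldehyde enantiomers, converting 11 into 17 and F7 into the diastereomeric adduct F8. The two are separated by chromatography and the fallback rejoins at 17, at the cost of half the material.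

**Step 2.** The methyl and silylmethyl groups on C1 differ only moderately in size, so facial selectivity at C5 may be modest, and the Lewis acid may eliminate methanol from 7. Fallback: C5 is set under thermodynamic rather than kinetic control. It sets out from 5: MeLi (THF, 0 °C) frees the lithium enolate, and ethyl formate gives the enol (S)-2-(hydroxymethylene)-3-methyl-3-{[dimethyl(propan-2-yloxy)silyl]methyl}cyclopentan-1-one F9, which has no stereocentre at C5. Acetalisation with trimethyl orthoformate and catalytic PPTS under equilibrating conditions lets C5 settle trans to the larger C1 substituent and rejoins at 7.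

**Step 6.** Several processes can fail: lithiation of 12 at the methyl group instead of the silyl-bearing carbon, E/Z scrambling of the borane (loss of anti selectivity), mismatched double diastereoselection, slow addition to a neopentyl aldehyde carrying a free tertiary hydroxyl, and Peterson elimination on work-up. Fallback: the reagent is made isolable and the chirality catalytic. It sets out from 12: allyllithium 13 is quenched with 2-isopropoxy-4,4,5,5-tetramethyl-1,3,2-dioxaborolane to give the pinacol (E)-[2-methyl-3-(trimethylsilyl)allyl]boronate F10, which is purified to a single regio- and stereoisomer. F10 adds to 11 under chiral binaphthyl phosphoric acid catalysis (5 mol %, PhMe, −30 °C) through the same chair, and the fallback rejoins at 17.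

**Step 7.** The ionised acetal carbon may be captured by the tethered allylsilane before collidine traps it, which would give a useless C6 methyl ether; silylation of the congested tertiary C4 hydroxyl may also be incomplete. Fallback: protection and unmasking are separated, and the unmasking mechanism is changed. It sets out from 17: TESOTf and 2,6-lutidine at −78 to −40 °C, where dimethyl acetals are not activated, give 18, which is isolated. The acetal is then cleaved by specific-acid hydrolysis in a water-rich medium (PPTS, acetone–H2O), where solvent water rather than the alkene captures the oxocarbenium ion. The fallback rejoins at 20 and makes no new compound.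

**Step 9.** The slow acylation of a hindered alcohol at 80 °C may allow Z to E isomerisation of the angeloyl unit. Fallback: the Z-alkene is built on the ester. It sets out from 21, which is acylated with 2-[bis(2,2,2-trifluoroethoxy)phosphoryl]propanoic acid (DCC, DMAP, CH2Cl2) to the phosphonate ester, (1S,4R,5S,6S,10R)-4,10-bis(triethylsilyloxy)dauc-8-en-6-yl 2-[bis(2,2,2-trifluoroethoxy)phosphoryl]propanoate F11. Still–Gennari olefination (KN(SiMe3)2, 18-crown-6, acetaldehyde, THF, −78 °C) gives the Z-configured ester and rejoins at 24.

## Further compounds

F1 | step 8 | (1S,4R,5S,6R,10R)-4,10-bis(triethylsilyloxy)dauc-8-en-6-ol (C6 epimer of 21) | O[C@@H]1CC(C)=C[C@@H](O[Si](CC)(CC)CC)[C@@]2(C)CC[C@@](O[Si](CC)(CC)CC)(C(C)C)[C@H]12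
F2 | step 1 | mirror-image enolate of 4 (chloromagnesium enolate, R at the quaternary carbon) | Cl[Mg]OC1=C[C@](C)(C[Si](C)(C)OC(C)C)CC1
F3 | step 1 | (R)-3-methyl-3-{[dimethyl(propan-2-yloxy)silyl]methyl}-1-(trimethylsilyloxy)cyclopent-1-ene | C[Si](C)(C)OC1=C[C@](C)(C[Si](C)(C)OC(C)C)CC1
F4 | step 1 | (2R,3R)-2-(dimethoxymethyl)-3-methyl-3-{[dimethyl(propan-2-yloxy)silyl]methyl}cyclopentan-1-one | COC(OC)[C@@H]1C(=O)CC[C@@]1(C)C[Si](C)(C)OC(C)C
F5 | step 1 | (1S,2S,3R)-2-(dimethoxymethyl)-3-methyl-1-(propan-2-yl)-3-{[dimethyl(propan-2-yloxy)silyl]methyl}cyclopentan-1-ol | COC(OC)[C@@H]1[C@@](O)(C(C)C)CC[C@@]1(C)C[Si](C)(C)OC(C)C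
F6 | step 1 | (1S,2S,3R)-2-(dimethoxymethyl)-3-(hydroxymethyl)-3-methyl-1-(propan-2-yl)cyclopentan-1-ol | COC(OC)[C@@H]1[C@@](O)(C(C)C)CC[C@@]1(C)CO
F7 | step 1 | (1R,2S,3S)-2-(dimethoxymethyl)-3-hydroxy-1-methyl-3-(propan-2-yl)cyclopentane-1-carbaldehyde | COC(OC)[C@@H]1[C@@](O)(C(C)C)CC[C@@]1(C)C=O
F8 | step 1 | (1S,2S,3R)-2-(dimethoxymethyl)-3-[(1S,2R)-1-hydroxy-3-methyl-2-(trimethylsilyl)but-3-en-1-yl]-3-methyl-1-(propan-2-yl)cyclopentan-1-ol (diastereomer of 17) | COC(OC)[C@@H]1[C@@](O)(C(C)C)CC[C@@]1(C)[C@H](O)[C@H]([Si](C)(C)C)C(C)=C
F9 | step 2 | (S)-2-(hydroxymethylene)-3-methyl-3-{[dimethyl(propan-2-yloxy)silyl]methyl}cyclopentan-1-one (enol form) | OC=C1C(=O)CC[C@]1(C)C[Si](C)(C)OC(C)C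
F10 | step 6 | (E)-4,4,5,5-tetramethyl-2-[2-methyl-3-(trimethylsilyl)allyl]-1,3,2-dioxaborolane | C[Si](C)(C)/C=C(\C)CB1OC(C)(C)C(C)(C)O1
F0 | step 7 | none | none
F11 | step 9 | (1S,4R,5S,6S,10R)-4,10-bis(triethylsilyloxy)dauc-8-en-6-yl 2-[bis(2,2,2-trifluoroethoxy)phosphoryl]propanoate | CC(C(=O)O[C@H]1CC(C)=C[C@@H](O[Si](CC)(CC)CC)[C@@]2(C)CC[C@@](O[Si](CC)(CC)CC)(C(C)C)[C@H]12)P(=O)(OCC(F)(F)F)OCC(F)(F)F
A1 | alternative 1 | 1-diazo-4-(2-methoxy-4-methylphenyl)butan-2-one | COc1cc(C)ccc1CCC(=O)C=[N+]=[N-]
A2 | alternative 1 | (R)-4-methoxy-6-methyl-3,8a-dihydroazulen-1(2H)-one | COC1=C2CCC(=O)[C@@H]2C=CC(C)=C1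
A3 | alternative 2 | 3-(1-methyl-2,7-dioxocycloheptyl)propanal | CC1(CCC=O)C(=O)CCCCC1=O
A4 | alternative 2 | cis-fused 5-hydroxy-1-methylhydroazulene-4,10-dione (target numbering) | O=C1CCCC[C@]2(O)C(=O)CC[C@]12C
A5 | alternative 3 | (S)-Wieland–Miescher ketone | C[C@]12CCC(=O)C=C1CCCC2=O
A6 | alternative 3 | cis-decalin 4,6-dihydroxy-4-isopropyl-1-methyl-5-mesylate with C10 ethylene ketal (target numbering) | CC(C)[C@]1(O)CC[C@]2(C)C3(OCCO3)CCC[C@]2(O)[C@H]1OS(C)(=O)=O
A7 | alternative 3 | trans-fused 4-hydroxy-4-isopropyl-1-methylhydroazulen-6-one with C10 ethylene ketal (target numbering) | O=C1CCCC3(OCCO3)[C@@]2(C)CC[C@@](O)(C(C)C)[C@H]12
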